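The earlier runs and the new flask stem from a simulated flask with constants of no real substance.

Which flask holds the most target at 3.0 d, and how much? Here is the bench as I hand it to you.

| flask | substrate | gas | initiator | remark | time |
|---|---|---|---|---|---|
| Wednesday's | 0.012 M | 18 mM (held) | 5 mM | run made earlier |  |
| Sunday's | 0.069 M | 18 mM (held) | 5 mM | run made earlier |  |
| Monday's | 0.050 M | 18 mM (held) | 3.1 mM | run made earlier |  |
| theta | 0.050 M | 18 mM (held) | 5.0 mM |  | 3.0 d |
| beta | 0.015 M | 18 mM (held) | 10 mM |  | 3.0 d |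
| zeta | 0.030 M | 18 mM (held) | 1.5 mM |  | 3.0 d |
| delta | 0.025 M | 18 mM (held) | 5.0 mM |  | 3.0 d |
| alpha | 0.080 M | 18 mM (held) | 5.0 mM |  | 3.0 d |

| run | time / d | target / % | substrate / % |
|---|---|---|---|
| Wednesday's | 0.250 | 50.4 | 0.3 |
| Wednesday's | 0.417 | 53.5 | 0 |
| Wednesday's | 0.833 | 54.2 | 0 |
| Wednesday's | 1.67 | 51.9 | 0 |
| Wednesday's | 3.00 | 48.0 | 0.2 |
| Sunday's | 0.625 | 28.4 | 41.8 |
| Sunday's | 1.25 | 45.0 | 28.1 |
| Sunday's | 1.67 | 49.6 | 23.4 |
| Sunday's | 2.50 | 51.7 | 20.6 |
| Sunday's | 3.00 | 51.1 | 19.6 |
| Monday's | 0.625 | 34.0 | 39.0 |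
| Monday's | 1.25 | 54.1 | 23.3 |
| Monday's | 1.67 | 58.8 | 18.5 |
| Monday's | 2.50 | 60.7 | 14.4 |
| Monday's | 3.00 | 60.6 | 13.9 |

(each reading ± 0.3 percentage points)

1. ranking by amount of target, in percent of the substrate charged, from high to low, at 3.0 d (theta / beta / zeta / delta / alpha)
2. the amount of target, in percent of the substrate charged of the flask you put first, at 3.0 d
3. the amount of target, in percent of the substrate charged of the flask you put last, at 3.0 d

- at the start none of the gas is in solution

Each flask is charged with less initiator than substrate, so I keep the initiator's balance. My assumption is that each initiator gives 2 radicals and each radical that stops takes one substrate with it. For zeta: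

toll = 2[initiator]/[substrate], at the start, = 10.0%

Call this the toll: the ceiling on the share of the charged substrate lost to the initiator. Wednesday's flask has a toll of 83.3%, yet it read 54.2% target, with substrate down to 0.3% by 0.250 d.

Target also fades. Wednesday's flask gives

k = ln(54.2%/48.0%)/(3.00 d − 0.833 d) = 0.0561 d⁻¹

Monday's flask had 34.0% of its 60.6% by 0.625 d, so I date zeta's target from then:

zeta: (1 − toll) exp(−k(3.0 d − 0.625 d)) = 78.8%

Theta's toll is 20.0%, more than zeta's, and delta's is 40.0%, which leaves about 52.5% if delta pays it in full. Alpha stalls with initiator as limiting reagent, so I give it Sunday's amount of target, or 44.1%. Beta's toll, 133%, is higher than Wednesday's, so I expect beta below Wednesday's 48.0%. Don't add initiator to zeta, since that raises its toll.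

The forecast gave zeta > theta > delta > alpha > beta, with 67% and 38%: “Beta is fastest, so it has the worst selectivity and the longest decay”.

The flasks give zeta > theta > delta > alpha > beta, with 76.6% and 35.2%.

    substrate + initiating radical → chain carrier (k = 2.70 × 10⁵ M⁻¹ h⁻¹)
    substrate ⇌ dormant form (K = 0.330, k = 0.0770 h⁻¹)
    2 chain carrier → ended chains (k = 1.10 × 10⁶ M⁻¹ s⁻¹)
    initiator → 2 initiating radical (k = 0.150 h⁻¹)
    partner + chain carrier → target + initiating radical (k = 8.90 × 10⁵ M⁻¹ h⁻¹)
    gas ⇌ partner, rate k6*(csat - [partner]) (kL = 0.170 h⁻¹)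
    target → over-reaction product (k = 0.00270 h⁻¹)

In zeta, ended chains stand at 10.0% against a toll of 10.0%, with initiator at 0%, and my figure lies 2.2 percentage points above its target. Now take the neighbour of zeta charged with 0.12 M of substrate. Its toll is 2.50%, and at 3.00 d its ended chains stand at 2.50%, with initiator at 0%. Substrate remains at 56.7%, dormant form at 18.7% and target at 19.1%.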